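**Plan**
- Numbering: the side chain runs from benzylic C1 to C15 (the CMe2 carbon of the oxolane, ring B); ring A is the arene. The E C2=C3 olefin has its methyl on C3 and the arylmethyl carbon on C2, which is the pattern left by syn-methylalumination of a C2≡C3 terminal alkyne and benzylation at C2.
- Retrosynthesis: with acetate and OH groups exchanged for silyl ethers, C1–C2 and C3–CH3 are cut together (benzylic chloride, Me3Al, alkyne). Then C4–C5 is cut (allenylboronate plus C5 enal), then C11–C12 (alkenylzinc plus 2-sulfonyl oxolane), then both C15–CH3 bonds (Grignard on a lactone).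
- Forward: ring B is made first from (S)-α-hydroxy-γ-butyrolactone. A geraniol-derived C5–C11 alkenyl iodide is joined at C11–C12, C2–C4 are added at C5, and ring A (from 4-methoxy-2-methylphenol) is attached last, before the acetate endgame.
- Stereocentres: C14 comes from the chiral pool (the lactone is the reduced form of (S)-malic acid). C12 is set by substrate control, the alkenyl group entering the ring-B oxocarbenium ion cis to the C14 silyloxy group. C5 is set by a chiral phosphoric acid catalyst.
- Olefins: C6=C7 comes from geraniol, C10=C11 from syn-hydrozirconation and iodination, C2=C3 from syn-carboalumination.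

Key step: step 20

Assumption: (R)-TRIP is taken to deliver the allenyl group to the Re face of the C5 aldehyde, as this catalyst class does in the related allylborations, which gives the 5R carbinol; if the sense is opposite, the mirror-image catalyst is used.

Step 1
Reactants: 1 4-methoxy-2-methylphenol
Product: 2 2-hydroxy-5-methoxy-3-methylbenzaldehyde
Conditions: MgCl2, Et3N, (CH2O)n, MeCN, reflux; aq. HCl
Reagents that add atoms: paraformaldehyde as formaldehyde, C=O
Why: Magnesium-phenoxide-directed ortho-formylation (Casnati–Skattebøl reaction) can only reach the single free ortho position, the other being blocked by methyl and the para position by methoxy.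

Step 2
Reactants: 2 2-hydroxy-5-methoxy-3-methylbenzaldehyde
Product: 3 2-[(tert-butyldimethylsilyl)oxy]-5-methoxy-3-methylbenzaldehyde
Conditions: TBSCl, imidazole, DMF, rt
Reagents that add atoms: tert-butyldimethylsilyl chloride, CC(C)(C)[Si](C)(C)Cl
Why: Routine silylation of a phenol masks the acidic OH from the organometallic reagents of steps 3 and 20 and is reversed by fluoride at the end.

Step 3
Reactants: 3 2-[(tert-butyldimethylsilyl)oxy]-5-methoxy-3-methylbenzaldehyde
Product: 4 {2-[(tert-butyldimethylsilyl)oxy]-5-methoxy-3-methylphenyl}methanol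
Conditions: i-Bu2AlH, CH2Cl2, −78 °C; aq. potassium sodium tartrate
Reagents that add atoms: none
Why: Low-temperature hydride reduction through a non-basic aluminium alkoxide should give the benzylic alcohol without migration of the aryl silyl group to the new oxygen.

Step 4
Reactants: 4 {2-[(tert-butyldimethylsilyl)oxy]-5-methoxy-3-methylphenyl}methanol
Product: 5 tert-butyl[2-(chloromethyl)-4-methoxy-6-methylphenoxy]dimethylsilane
Conditions: PPh3 and NCS premixed, THF, 0 °C to rt
Reagents that add atoms: N-chlorosuccinimide, O=C1CCC(=O)N1Cl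
Why: Appel-type chlorination via the alkoxyphosphonium salt converts the electron-rich benzylic alcohol to the chloride under neutral conditions that spare the aryl silyl ether.

Step 5
Reactants: 6 (3S)-3-hydroxyoxolan-2-one
Product: 7 (3S)-3-[(tert-butyldimethylsilyl)oxy]oxolan-2-one
Conditions: TBSCl, imidazole, DMF, rt
Reagents that add atoms: tert-butyldimethylsilyl chloride, CC(C)(C)[Si](C)(C)Cl
Why: Standard silylation of the secondary alcohol protects the future C14 oxygen and later serves as the stereodirecting group on ring B.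

Step 6
Reactants: 7 (3S)-3-[(tert-butyldimethylsilyl)oxy]oxolan-2-one
Product: 8 (3S)-3-[(tert-butyldimethylsilyl)oxy]-4-methylpentane-1,4-diol
Conditions: MeMgBr (2.5 equiv), THF, −20 to 0 °C; aq. NH4Cl
Reagents that add atoms: methylmagnesium bromide, C[Mg]Br
Why: Double Grignard addition to the lactone carbonyl builds the C15 dimethylcarbinol and frees the C12 primary alcohol, while C14 is untouched and keeps the S configuration of the starting lactone.

Step 7
Reactants: 8 (3S)-3-[(tert-butyldimethylsilyl)oxy]-4-methylpentane-1,4-diol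
Product: 10 (4S)-4-[(tert-butyldimethylsilyl)oxy]-5,5-dimethyloxolan-2-ol as both anomers, via hydroxy aldehyde 9 (not isolated)
Conditions: SO3·pyridine, DMSO, i-Pr2NEt, CH2Cl2, 0 °C
Reagents that add atoms: none
Why: Parikh–Doering oxidation acts only on the primary alcohol, since the tertiary one cannot be oxidised, and the γ-hydroxy aldehyde should close spontaneously to the five-membered lactol (ring B).

Step 8
Reactants: 10 (4S)-4-[(tert-butyldimethylsilyl)oxy]-5,5-dimethyloxolan-2-ol
Product: 11 tert-butyl{[(3S)-2,2-dimethyl-5-(phenylsulfonyl)oxolan-3-yl]oxy}dimethylsilane as both C5 epimers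
Conditions: PhSO2H, CaCl2, CH2Cl2, rt
Reagents that add atoms: benzenesulfinic acid, O=S(O)c1ccccc1
Why: Acid-mediated exchange of the anomeric hydroxyl for sulfinate is the known route from lactols to 2-sulfonyl cyclic ethers, which are storable oxocarbenium precursors; the epimer mixture converges in step 15.

Step 9
Reactants: 12 geraniol, (2E)-3,7-dimethylocta-2,6-dien-1-ol
Product: 13 1-({[(2E)-3,7-dimethylocta-2,6-dien-1-yl]oxy}methyl)-4-methoxybenzene
Conditions: NaH, PMBCl, Bu4NI (cat.), THF/DMF, 0 °C to rt
Reagents that add atoms: 4-methoxybenzyl chloride, COc1ccc(CCl)cc1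
Why: Williamson etherification gives a C5–O protecting group that tolerates peracid, periodic acid, organolithiums and zirconium hydride and is later removed oxidatively without touching silyl ethers.

Step 10
Reactants: 13 1-({[(2E)-3,7-dimethylocta-2,6-dien-1-yl]oxy}methyl)-4-methoxybenzene
Product: 14 racemic 3-{(3E)-5-[(4-methoxybenzyl)oxy]-3-methylpent-3-en-1-yl}-2,2-dimethyloxirane
Conditions: mCPBA, NaHCO3, CH2Cl2, −20 to 0 °C
Reagents that add atoms: 3-chloroperoxybenzoic acid, OOC(=O)c1cccc(Cl)c1
Why: Prilezhaev epoxidation should select the more electron-rich distal olefin, the proximal one being deactivated by the allylic ether oxygen; the epoxide configuration is irrelevant because this carbon pair is cleaved next.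

Step 11
Reactants: 14 racemic 3-{(3E)-5-[(4-methoxybenzyl)oxy]-3-methylpent-3-en-1-yl}-2,2-dimethyloxirane
Product: 16 (4E)-6-[(4-methoxybenzyl)oxy]-4-methylhex-4-enal, via diol 15 (not isolated)
Conditions: H5IO6, THF/H2O, 0 °C
Reagents that add atoms: none
Why: Acidic epoxide hydrolysis followed in the same flask by periodate glycol cleavage releases the C10 aldehyde and acetone and leaves the E C6=C7 olefin inherited from geraniol untouched.

Step 12
Reactants: 16 (4E)-6-[(4-methoxybenzyl)oxy]-4-methylhex-4-enal
Product: 17 1-methoxy-4-({[(2E)-3-methylhept-2-en-6-yn-1-yl]oxy}methyl)benzene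
Conditions: dimethyl (1-diazo-2-oxopropyl)phosphonate, K2CO3, MeOH, 0 °C to rt
Reagents that add atoms: dimethyl (1-diazo-2-oxopropyl)phosphonate, COP(=O)(OC)C(=[N+]=[N-])C(C)=O
Why: Seyferth–Gilbert homologation in its Ohira–Bestmann form converts the aldehyde to the terminal alkyne under mild base that does not disturb the olefin or the benzylic ether.

Step 13
Reactants: 17 1-methoxy-4-({[(2E)-3-methylhept-2-en-6-yn-1-yl]oxy}methyl)benzene
Product: 19 1-methoxy-4-({[(2E)-3-methyloct-2-en-6-yn-1-yl]oxy}methyl)benzene, via lithium acetylide 18 (not isolated)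
Conditions: n-BuLi, THF, −78 °C; MeI, DMPU, −78 °C to rt
Reagents that add atoms: iodomethane, CI
Why: Acetylide alkylation installs the carbon that becomes the methyl branch on C11.

Step 14
Reactants: 19 1-methoxy-4-({[(2E)-3-methyloct-2-en-6-yn-1-yl]oxy}methyl)benzene
Product: 21 1-({[(2E,6E)-7-iodo-3-methylocta-2,6-dien-1-yl]oxy}methyl)-4-methoxybenzene, via alkenylzirconocene chloride 20 (not isolated)
Conditions: Cp2Zr(H)Cl (2.2 equiv), THF, 50 °C; then I2, 0 °C
Reagents that add atoms: iodine, II
Why: syn-Hydrozirconation of the 2-alkyne, equilibrated with excess hydride so that zirconium settles on the less hindered methyl-bearing carbon C11, followed by iodinolysis with retention, should give the alkenyl iodide with the methyl cis to C9.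

Step 15
Reactants: 21 1-({[(2E,6E)-7-iodo-3-methylocta-2,6-dien-1-yl]oxy}methyl)-4-methoxybenzene; 11 tert-butyl{[(3S)-2,2-dimethyl-5-(phenylsulfonyl)oxolan-3-yl]oxy}dimethylsilane
Product: 24 tert-butyl({(3S,5S)-5-[(2E,6E)-8-[(4-methoxybenzyl)oxy]-6-methylocta-2,6-dien-2-yl]-2,2-dimethyloxolan-3-yl}oxy)dimethylsilane, via alkenyllithium 22 (not isolated), via alkenylzinc bromide 23 (not isolated)
Conditions: 21, t-BuLi (2 equiv), Et2O, −78 °C; ZnBr2, THF, −78 to 0 °C; then 11, THF, 0 °C to rt
Reagents that add atoms: none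
Why: Zinc-assisted loss of sulfinate from 11 gives the ring-B oxocarbenium ion, which the alkenylzinc reagent captures with retention of olefin geometry (the known substitution of 2-sulfonyl cyclic ethers by organozinc reagents); attack on the inside face of the envelope that holds the C14 silyloxy group pseudoaxial, a conformer also favoured by the C15 gem-dimethyl group, should place the chain cis to the C14 oxygen and set C12 as S.

Step 16
Reactants: 24 tert-butyl({(3S,5S)-5-[(2E,6E)-8-[(4-methoxybenzyl)oxy]-6-methylocta-2,6-dien-2-yl]-2,2-dimethyloxolan-3-yl}oxy)dimethylsilane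
Product: 25 (2E,6E)-7-{(2S,4S)-4-[(tert-butyldimethylsilyl)oxy]-5,5-dimethyloxolan-2-yl}-3-methylocta-2,6-dien-1-ol
Conditions: DDQ (1.2 equiv), CH2Cl2/pH 7 buffer, 0 °C
Reagents that add atoms: none
Why: Oxidative cleavage of the 4-methoxybenzyl ether by DDQ is much faster than attack on the simple allylic ether of ring B and leaves the silyl ether intact.

Step 17
Reactants: 25 (2E,6E)-7-{(2S,4S)-4-[(tert-butyldimethylsilyl)oxy]-5,5-dimethyloxolan-2-yl}-3-methylocta-2,6-dien-1-ol
Product: 26 (2E,6E)-7-{(2S,4S)-4-[(tert-butyldimethylsilyl)oxy]-5,5-dimethyloxolan-2-yl}-3-methylocta-2,6-dienal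
Conditions: MnO2, CH2Cl2, rt
Reagents that add atoms: none
Why: Manganese dioxide oxidises only the allylic primary alcohol and should give the E enal without olefin isomerisation.

Step 18
Reactants: 26 (2E,6E)-7-{(2S,4S)-4-[(tert-butyldimethylsilyl)oxy]-5,5-dimethyloxolan-2-yl}-3-methylocta-2,6-dienal; 27 4,4,5,5-tetramethyl-2-(propa-1,2-dien-1-yl)-1,3,2-dioxaborolane
Product: 29 (4R,5E,9E)-10-{(2S,4S)-4-[(tert-butyldimethylsilyl)oxy]-5,5-dimethyloxolan-2-yl}-6-methylundeca-5,9-dien-1-yn-4-ol, via pinacol borate ester 28 (not isolated)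
Conditions: (R)-TRIP [(R)-3,3′-bis(2,4,6-triisopropylphenyl)-1,1′-binaphthyl-2,2′-diyl hydrogen phosphate] (10 mol %), 4 Å molecular sieves, toluene, 0 °C; aqueous work-up
Reagents that add atoms: none
Why: In this chiral-phosphoric-acid-catalysed propargylation the acid binds boronate and aldehyde in a closed six-membered SE2′ transition state, so the allenyl reagent gives only the homopropargylic alcohol, and the (R)-catalyst should direct attack to the Re face and set C5 as R under catalyst control, the remote C12 and C14 centres having no influence.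

Step 19
Reactants: 29 (4R,5E,9E)-10-{(2S,4S)-4-[(tert-butyldimethylsilyl)oxy]-5,5-dimethyloxolan-2-yl}-6-methylundeca-5,9-dien-1-yn-4-ol
Product: 30 triethylsilyl ether of 29 (the C2–C15 alkyne with C5 OSiEt3 and C14 OSiMe2t-Bu; 5R,12S,14S)
Conditions: TESCl, imidazole, CH2Cl2, 0 °C to rt
Reagents that add atoms: chlorotriethylsilane, CC[Si](Cl)(CC)CC
Why: Silylation removes the only acidic OH before the alane chemistry, and the triethylsilyl group can later be cleaved selectively in the presence of the two tert-butyldimethylsilyl ethers.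

Step 20
Reactants: 30 triethylsilyl ether of 29; 31 trimethylaluminium; 5 tert-butyl[2-(chloromethyl)-4-methoxy-6-methylphenoxy]dimethylsilane
Product: 33 fully silylated target skeleton (aryl and C14 tert-butyldimethylsilyl ethers and C5 triethylsilyl ether), via alkenyldimethylalane 32 (not isolated)
Conditions: 31 (2 equiv), Cp2ZrCl2 (0.25 equiv), ClCH2CH2Cl, 0 °C to rt; solvent and excess 31 removed in vacuo; then 5, NiCl2(PPh3)2 (5 mol %) pre-reduced with n-BuLi (10 mol %) to zerovalent nickel, THF, rt
Reagents that add atoms: none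
Why: Cp2ZrCl2 activates 31 for four-centre syn-carbometalation of the terminal alkyne (Negishi zirconium-catalysed carboalumination), placing methyl on the internal carbon C3 and aluminium on C2 to give the E alkenylalane 32. After excess 31 is pumped off, zerovalent nickel inserts into the benzylic C–Cl bond of 5, the alkenyl group is transferred from aluminium and reductive elimination with retention forms C1–C2; the closest precedent is the one-pot carboalumination and nickel-catalysed benzylation used for prenylated quinone side chains. No ring closes and no stereocentre is formed; the step only has to fix the C2=C3 geometry, which follows from syn addition and retention in transmetalation and reductive elimination. Regiochemistry is secure because the alkyne is terminal and flanked only by a CH2 group, and chemoselectivity because the other two olefins are trisubstituted and inert to carboalumination while every oxygen is silylated or an ether and cannot quench the alane. Bringing ring A in as a benzylic electrophile fixes attachment at the intended ring carbon and avoids the ortho/para and SN2′ ambiguities of a phenol allylation.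

Step 21
Reactants: 33 fully silylated target skeleton
Product: 34 C5 alcohol with both tert-butyldimethylsilyl ethers retained
Conditions: PPTS (cat.), MeOH/CH2Cl2, 0 °C
Reagents that add atoms: none
Why: Mild acid methanolysis removes the triethylsilyl ether much faster than the hindered secondary and the aryl tert-butyldimethylsilyl ethers.

Step 22
Reactants: 34 C5 alcohol
Product: 35 C5 acetate with both tert-butyldimethylsilyl ethers retained
Conditions: Ac2O, pyridine, DMAP (cat.), CH2Cl2, 0 °C to rt
Reagents that add atoms: acetic anhydride, CC(=O)OC(C)=O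
Why: DMAP-catalysed acylation of the only free hydroxyl proceeds with retention at C5.

Step 23
Reactants: 35 C5 acetate
Product: 36 (2E,5R,6E,10E)-1-(2-hydroxy-5-methoxy-3-methylphenyl)-11-[(2S,4S)-4-hydroxy-5,5-dimethyloxolan-2-yl]-3,7-dimethyldodeca-2,6,10-trien-5-yl acetate (CNP0148147.2)
Conditions: Bu4NF, AcOH (1:1), THF, 0 °C to rt
Reagents that add atoms: none
Why: Fluoride cleaves both silyl ethers, and buffering with acetic acid keeps the medium non-basic so that the C5 acetate should neither hydrolyse nor migrate.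

**Compound list**

1 | 4-methoxy-2-methylphenol | COc1ccc(O)c(C)c1 | starting material
2 | 2-hydroxy-5-methoxy-3-methylbenzaldehyde | COc1cc(C)c(O)c(C=O)c1 | intermediate
3 | 2-[(tert-butyldimethylsilyl)oxy]-5-methoxy-3-methylbenzaldehyde | COc1cc(C)c(O[Si](C)(C)C(C)(C)C)c(C=O)c1 | intermediate
4 | {2-[(tert-butyldimethylsilyl)oxy]-5-methoxy-3-methylphenyl}methanol | COc1cc(C)c(O[Si](C)(C)C(C)(C)C)c(CO)c1 | intermediate
5 | tert-butyl[2-(chloromethyl)-4-methoxy-6-methylphenoxy]dimethylsilane | COc1cc(C)c(O[Si](C)(C)C(C)(C)C)c(CCl)c1 | intermediate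
6 | (3S)-3-hydroxyoxolan-2-one [(S)-α-hydroxy-γ-butyrolactone] | O[C@H]1CCOC1=O | starting material
7 | (3S)-3-[(tert-butyldimethylsilyl)oxy]oxolan-2-one | CC(C)(C)[Si](C)(C)O[C@H]1CCOC1=O | intermediate
8 | (3S)-3-[(tert-butyldimethylsilyl)oxy]-4-methylpentane-1,4-diol | OCC[C@H](O[Si](C)(C)C(C)(C)C)C(C)(C)O | intermediate
9 | (3S)-3-[(tert-butyldimethylsilyl)oxy]-4-hydroxy-4-methylpentanal | O=CC[C@H](O[Si](C)(C)C(C)(C)C)C(C)(C)O | intermediate (not isolated)
10 | (4S)-4-[(tert-butyldimethylsilyl)oxy]-5,5-dimethyloxolan-2-ol, both anomers | OC1C[C@H](O[Si](C)(C)C(C)(C)C)C(C)(C)O1 | intermediate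
11 | tert-butyl{[(3S)-2,2-dimethyl-5-(phenylsulfonyl)oxolan-3-yl]oxy}dimethylsilane, both C5 epimers | O=S(=O)(c1ccccc1)C1C[C@H](O[Si](C)(C)C(C)(C)C)C(C)(C)O1 | intermediate
12 | geraniol, (2E)-3,7-dimethylocta-2,6-dien-1-ol | CC(C)=CCC/C(C)=C/CO | starting material
13 | 1-({[(2E)-3,7-dimethylocta-2,6-dien-1-yl]oxy}methyl)-4-methoxybenzene | COc1ccc(COC/C=C(\C)CCC=C(C)C)cc1 | intermediate
14 | racemic 3-{(3E)-5-[(4-methoxybenzyl)oxy]-3-methylpent-3-en-1-yl}-2,2-dimethyloxirane | COc1ccc(COC/C=C(\C)CCC2OC2(C)C)cc1 | intermediate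
15 | racemic (6E)-8-[(4-methoxybenzyl)oxy]-2,6-dimethyloct-6-ene-2,3-diol | COc1ccc(COC/C=C(\C)CCC(O)C(C)(C)O)cc1 | intermediate (not isolated)
16 | (4E)-6-[(4-methoxybenzyl)oxy]-4-methylhex-4-enal | COc1ccc(COC/C=C(\C)CCC=O)cc1 | intermediate
17 | 1-methoxy-4-({[(2E)-3-methylhept-2-en-6-yn-1-yl]oxy}methyl)benzene | COc1ccc(COC/C=C(\C)CCC#C)cc1 | intermediate
18 | lithium acetylide of 17 | COc1ccc(COC/C=C(\C)CCC#C[Li])cc1 | intermediate (not isolated)
19 | 1-methoxy-4-({[(2E)-3-methyloct-2-en-6-yn-1-yl]oxy}methyl)benzene | COc1ccc(COC/C=C(\C)CCC#CC)cc1 | intermediate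
20 | chlorobis(cyclopentadienyl)zirconium alkenyl from 19, zirconium on C11 trans to C9 | COc1ccc(COC/C=C(\C)CC/C=C(\C)[Zr](Cl)(C2C=CC=C2)C2C=CC=C2)cc1 | intermediate (not isolated)
21 | 1-({[(2E,6E)-7-iodo-3-methylocta-2,6-dien-1-yl]oxy}methyl)-4-methoxybenzene | COc1ccc(COC/C=C(\C)CC/C=C(\C)I)cc1 | intermediate
22 | alkenyllithium from 21, lithium in place of iodine with geometry retained | COc1ccc(COC/C=C(\C)CC/C=C(\C)[Li])cc1 | intermediate (not isolated)
23 | alkenylzinc bromide from 22, ZnBr in place of lithium with geometry retained | COc1ccc(COC/C=C(\C)CC/C=C(\C)[Zn]Br)cc1 | intermediate (not isolated)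
24 | tert-butyl({(3S,5S)-5-[(2E,6E)-8-[(4-methoxybenzyl)oxy]-6-methylocta-2,6-dien-2-yl]-2,2-dimethyloxolan-3-yl}oxy)dimethylsilane | COc1ccc(COC/C=C(\C)CC/C=C(\C)[C@@H]2C[C@H](O[Si](C)(C)C(C)(C)C)C(C)(C)O2)cc1 | intermediate
25 | (2E,6E)-7-{(2S,4S)-4-[(tert-butyldimethylsilyl)oxy]-5,5-dimethyloxolan-2-yl}-3-methylocta-2,6-dien-1-ol | OC/C=C(\C)CC/C=C(\C)[C@@H]1C[C@H](O[Si](C)(C)C(C)(C)C)C(C)(C)O1 | intermediate
26 | (2E,6E)-7-{(2S,4S)-4-[(tert-butyldimethylsilyl)oxy]-5,5-dimethyloxolan-2-yl}-3-methylocta-2,6-dienal | O=C/C=C(\C)CC/C=C(\C)[C@@H]1C[C@H](O[Si](C)(C)C(C)(C)C)C(C)(C)O1 | intermediate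
27 | 4,4,5,5-tetramethyl-2-(propa-1,2-dien-1-yl)-1,3,2-dioxaborolane (allenylboronic acid pinacol ester) | C=C=CB1OC(C)(C)C(C)(C)O1 | starting material
28 | pinacol borate ester of 29 (boron on the C5 oxygen) | C#CC[C@@H](OB1OC(C)(C)C(C)(C)O1)/C=C(\C)CC/C=C(\C)[C@@H]1C[C@H](O[Si](C)(C)C(C)(C)C)C(C)(C)O1 | intermediate (not isolated)
29 | (4R,5E,9E)-10-{(2S,4S)-4-[(tert-butyldimethylsilyl)oxy]-5,5-dimethyloxolan-2-yl}-6-methylundeca-5,9-dien-1-yn-4-ol | C#CC[C@@H](O)/C=C(\C)CC/C=C(\C)[C@@H]1C[C@H](O[Si](C)(C)C(C)(C)C)C(C)(C)O1 | intermediate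
30 | triethylsilyl ether of 29 (C2–C15 alkyne; 5R,12S,14S) | C#CC[C@H](/C=C(\C)CC/C=C(\C)[C@@H]1C[C@H](O[Si](C)(C)C(C)(C)C)C(C)(C)O1)O[Si](CC)(CC)CC | intermediate
31 | trimethylaluminium | C[Al](C)C | starting material
32 | (E)-alkenyldimethylalane from 30, AlMe2 on C2 and new methyl on C3, cis to each other | C[Al](C)/C=C(\C)C[C@H](/C=C(\C)CC/C=C(\C)[C@@H]1C[C@H](O[Si](C)(C)C(C)(C)C)C(C)(C)O1)O[Si](CC)(CC)CC | intermediate (not isolated)
33 | target skeleton with aryl and C14 tert-butyldimethylsilyl ethers and C5 triethylsilyl ether (2E,5R,6E,10E,12S,14S) | COc1cc(C)c(O[Si](C)(C)C(C)(C)C)c(C/C=C(\C)C[C@H](/C=C(\C)CC/C=C(\C)[C@@H]2C[C@H](O[Si](C)(C)C(C)(C)C)C(C)(C)O2)O[Si](CC)(CC)CC)c1 | intermediate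
34 | C5 alcohol of 33, both tert-butyldimethylsilyl ethers retained | COc1cc(C)c(O[Si](C)(C)C(C)(C)C)c(C/C=C(\C)C[C@@H](O)/C=C(\C)CC/C=C(\C)[C@@H]2C[C@H](O[Si](C)(C)C(C)(C)C)C(C)(C)O2)c1 | intermediate
35 | C5 acetate of 34 | COc1cc(C)c(O[Si](C)(C)C(C)(C)C)c(C/C=C(\C)C[C@H](/C=C(\C)CC/C=C(\C)[C@@H]2C[C@H](O[Si](C)(C)C(C)(C)C)C(C)(C)O2)OC(C)=O)c1 | intermediate
36 | (2E,5R,6E,10E)-1-(2-hydroxy-5-methoxy-3-methylphenyl)-11-[(2S,4S)-4-hydroxy-5,5-dimethyloxolan-2-yl]-3,7-dimethyldodeca-2,6,10-trien-5-yl acetate | COc1cc(C)c(O)c(C/C=C(\C)C[C@H](/C=C(\C)CC/C=C(\C)[C@@H]2C[C@H](O)C(C)(C)O2)OC(C)=O)c1 | target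

**Step count and risks**

Total steps: 23. Longest linear sequence: 15 steps (steps 9 to 23, from geraniol). The ring-B branch (steps 5 to 8) and the arene branch (steps 1 to 4) are run in parallel.

The three steps most likely to fail:

1. Step 15. The alkenylzinc reagent may capture the ring-B oxocarbenium ion with poor or reversed facial selectivity at C12, or sulfinate may be lost by elimination to the dihydrofuran. The fallback sets out from 10 and 21 and returns at 24. Lactol 10 is oxidised with TEMPO (cat.) and PhI(OAc)2 to (4S)-4-[(tert-butyldimethylsilyl)oxy]-5,5-dimethyloxolan-2-one F1. The alkenyllithium 22, made from 21 as before, is added to it at −78 °C to give the 2-alkenyl lactol F2. Ionic reduction of F2 with Et3SiH and BF3·OEt2 in CH2Cl2 at −78 °C then creates the C12 centre by hydride delivery instead of carbon delivery. This is the route to take if the carbon nucleophile proves to enter anti to the silyloxy group, because hydride would then enter on that same face and leave the alkenyl chain cis to the C14 oxygen, which is 24.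

2. Step 20. The Lewis-acidic alane may ionise or strip the allylic C5 silyl ether, methyl instead of alkenyl may be transferred to the benzylnickel intermediate, or 5 may homocouple. The fallback sets out from 30 and 5 and returns at 33, forming the same two bonds in separate operations with reversed polarity at the benzyl partner. Carboalumination of 30 as before is quenched with I2 to give the (E)-1-iodo-2-methylalkene F3. Chloride 5 is converted with zinc dust and LiCl in THF to the benzylzinc chloride F4. Pd(PPh3)4-catalysed Negishi coupling of F3 with F4 should then give 33 with retention of the E geometry.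

3. Step 18. The catalyst may give insufficient facial selectivity on the β,β-disubstituted enal, or an uncatalysed background addition may compete, and C5 epimers are unlikely to be separable. The fallback sets out from 26 and 27 and returns at 29. The allenylboronate is added with an achiral acid, diphenyl phosphate, to give the C5-epimeric homopropargylic alcohols F5. Acylation with vinyl acetate and Burkholderia cepacia lipase should convert only the 5R epimer (large alkenyl and medium propargyl substituent, the usual preference of lipases for secondary alcohols) into the (5R)-acetate F6. F6 is separated from the unreacted 5S alcohol by chromatography and methanolysed with K2CO3 in MeOH to 29. The 5S alcohol can be returned by Mitsunobu inversion.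

**Further compounds**

F1 | step 15 | (4S)-4-[(tert-butyldimethylsilyl)oxy]-5,5-dimethyloxolan-2-one | O=C1C[C@H](O[Si](C)(C)C(C)(C)C)C(C)(C)O1
F2 | step 15 | (4S)-4-[(tert-butyldimethylsilyl)oxy]-2-[(2E,6E)-8-[(4-methoxybenzyl)oxy]-6-methylocta-2,6-dien-2-yl]-5,5-dimethyloxolan-2-ol, both anomers | COc1ccc(COC/C=C(\C)CC/C=C(\C)C2(O)C[C@H](O[Si](C)(C)C(C)(C)C)C(C)(C)O2)cc1
F3 | step 20 | (E)-C2 iodide from 30, iodine on C2 and new methyl on C3 | I/C=C(\C)C[C@H](/C=C(\C)CC/C=C(\C)[C@@H]1C[C@H](O[Si](C)(C)C(C)(C)C)C(C)(C)O1)O[Si](CC)(CC)CC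
F4 | step 20 | {2-[(tert-butyldimethylsilyl)oxy]-5-methoxy-3-methylbenzyl}zinc chloride | COc1cc(C)c(O[Si](C)(C)C(C)(C)C)c(C[Zn]Cl)c1
F5 | step 18 | C5-epimeric mixture of 29 | C#CCC(O)/C=C(\C)CC/C=C(\C)[C@@H]1C[C@H](O[Si](C)(C)C(C)(C)C)C(C)(C)O1
F6 | step 18 | (5R)-acetate of 29 | C#CC[C@H](/C=C(\C)CC/C=C(\C)[C@@H]1C[C@H](O[Si](C)(C)C(C)(C)C)C(C)(C)O1)OC(C)=O
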